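## Retrosynthetic overview

- The strategy rests on C8, the branch point of the (6E,8Z)-diene: it is bonded to ethyl, to C7 of the E-alkene and doubly to C9. Both of its C–C single bonds are made from one gem-dibromide carbon (C8 of an (R)-C8–C13 dibromoalkene) in one sequential Negishi coupling with a C1–C7 (E)-alkenylzinc and diethylzinc.
- C13–C14 is cut by Suzuki coupling of the C1–C13 (E)-alkenylboronate with a C14–C24 (E)-alkenyl iodide. The C17 ketone, the C1 lactone carbonyl and the free hydroxyls are unveiled last.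
- C1–C7: the only ring, the six-membered O/C1–C5 dihydropyran, is formed first by a catalytic enantioselective hetero-Diels–Alder reaction and carried as its methyl acetal. No other ring is closed.
- C8–C13: C10 comes from an auxiliary-controlled propargylation. C14–C24: C21–C22 by carbocupration, C18–C19 by syn-aldol, C16–C17 by a chirality-transferring allenylzinc addition, the C14 iodide by hydrozirconation.

Key step: step 8

Remarks on the chemistry:
- Carbons are numbered from the lactone carbonyl (C1) to the acid carbon (C24). The configurations of the C1 acetal carbon and of the C17 carbinol carbon are immaterial, because both carbons become sp2 in step 28.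
- It is assumed that the (1R,2S)-aminoindanol-derived chromium catalyst of step 2 delivers the (2R,3S,6S) adduct. It is also assumed that the (S,S)-ruthenium catalyst of step 21 delivers the (R)-alcohol, with the alkynyl group in the role of the aryl group of an aryl ketone. If either sense were the opposite, the antipodal catalyst would be used.

## Route

**C1–C7 pyran alkyne**

Step 1
Reactants: 1 (E)-but-2-enal
Product: 2 (1E,3E)-1-methoxypenta-1,3-diene
Conditions: MeOCH2PPh3Cl, KOt-Bu, THF, 0 °C; then 1, 0 °C → rt; distillation (1E/1Z mixture carried on)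
Reagents that add atoms: (methoxymethyl)triphenylphosphonium chloride, COC[P+](c1ccccc1)(c1ccccc1)c1ccccc1.[Cl-]
Why: Wittig olefination with the methoxymethylene ylide converts the aldehyde into the enol ether, the 3E alkene being inherited from 1, and only the 1E isomer of the expected 1E/1Z mixture can reach the s-cis geometry needed in step 2.

Step 2
Reactants: 2 (1E,3E)-1-methoxypenta-1,3-diene; 3 3-(trimethylsilyl)prop-2-ynal
Product: 4 (2R,3S,6S)-6-methoxy-3-methyl-2-[(trimethylsilyl)ethynyl]-3,6-dihydro-2H-pyran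
Conditions: CrCl(L) (3 mol %; trivalent chromium, L = tridentate Schiff-base dianion from (1R,2S)-1-aminoindan-2-ol and 3-(1-adamantyl)-2-hydroxy-5-methylbenzaldehyde), 4 Å MS, neat, rt
Reagents that add atoms: none
Why: Endo-selective catalytic hetero-Diels–Alder reaction in which the E,E-diene and the endo alkynyl group should give the all-cis pyran, the chiral chromium Lewis acid choosing the aldehyde face and thereby setting C5, C4 and the C1 acetal carbon in one event.

Step 3
Reactants: 4 (2R,3S,6S)-6-methoxy-3-methyl-2-[(trimethylsilyl)ethynyl]-3,6-dihydro-2H-pyran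
Product: 5 (2R,3S,6S)-2-ethynyl-6-methoxy-3-methyl-3,6-dihydro-2H-pyran
Conditions: K2CO3, MeOH, 0 °C → rt
Reagents that add atoms: none
Why: Methoxide-mediated protodesilylation of the alkynylsilane leaves the base-stable mixed acetal and both stereocenters untouched.

**C8–C13 dibromide**

Step 4
Reactants: 6 (S)-4-benzyl-3-propionyloxazolidin-2-one; 7 3-bromo-1-(trimethylsilyl)prop-1-yne
Product: 9 (S)-4-benzyl-3-[(R)-2-methyl-5-(trimethylsilyl)pent-4-ynoyl]oxazolidin-2-one, via sodium Z-enolate 8 (not isolated)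
Conditions: NaN(SiMe3)2, THF, −78 °C; then 7, −78 → −40 °C
Reagents that add atoms: none
Why: Evans asymmetric alkylation in which the chelated Z-enolate is propargylated on the face opposite the benzyl group, which sets C10 as R.

Step 5
Reactants: 9 (S)-4-benzyl-3-[(R)-2-methyl-5-(trimethylsilyl)pent-4-ynoyl]oxazolidin-2-one
Product: 10 (R)-2-methyl-5-(trimethylsilyl)pent-4-yn-1-ol
Conditions: LiBH4, MeOH (1 equiv), Et2O, 0 °C
Reagents that add atoms: none
Why: Reductive cleavage of the N-acyloxazolidinone at the exocyclic carbonyl releases the primary alcohol without touching C10 or the silylalkyne.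

Step 6
Reactants: 10 (R)-2-methyl-5-(trimethylsilyl)pent-4-yn-1-ol
Product: 11 (R)-2-methyl-5-(trimethylsilyl)pent-4-ynal
Conditions: Dess–Martin periodinane, NaHCO3, CH2Cl2, 0 °C → rt; used crude
Reagents that add atoms: none
Why: Buffered Dess–Martin oxidation gives the α-branched aldehyde under neutral conditions, and immediate use should avoid epimerization at C10.

Step 7
Reactants: 11 (R)-2-methyl-5-(trimethylsilyl)pent-4-ynal
Product: 12 (R)-(6,6-dibromo-4-methylhex-5-en-1-yn-1-yl)trimethylsilane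
Conditions: CBr4, PPh3, Zn dust, CH2Cl2, rt (ylide preformed); then 11, 0 °C → rt
Reagents that add atoms: carbon tetrabromide, BrC(Br)(Br)Br
Why: Dibromo-olefination of the first stage of the Corey–Fuchs sequence, run with the zinc-modified ylide so that the medium stays near neutral and C10 is preserved.

**Key coupling and C1–C13 boronate**

Step 8
Reactants: 5 (2R,3S,6S)-2-ethynyl-6-methoxy-3-methyl-3,6-dihydro-2H-pyran; 12 (R)-(6,6-dibromo-4-methylhex-5-en-1-yn-1-yl)trimethylsilane; 13 diethylzinc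
Product: 17 (2S,3S,6S)-2-[(1E,3Z,5R)-3-ethyl-5-methyl-8-(trimethylsilyl)octa-1,3-dien-7-yn-1-yl]-6-methoxy-3-methyl-3,6-dihydro-2H-pyran, via alkenylzirconocene chloride 14 (not isolated), via alkenylzinc chloride 15 (not isolated), via bromodiene 16 (not isolated)
Conditions: 5, Cp2Zr(H)Cl, THF, rt; ZnCl2, THF, 0 °C; 12, Pd(DPEphos)Cl2 (5 mol %), 0 °C → rt; then 13, THF, rt → 50 °C
Reagents that add atoms: none
Why: Negishi coupling run as a three-component sequence on a 1,1-dibromoalkene: syn-hydrozirconation of 5 places zirconium on C7, transmetalation to zinc gives 15, and zerovalent palladium (formed from Pd(DPEphos)Cl2 and organozinc) inserts into the C–Br bond of 12 trans to the C10 branch and couples with retention to give bromodiene 16 with C7 trans to C10. Oxidative addition into the remaining, hindered C–Br bond gives a dienylpalladium bromide that equilibrates about C8=C9 through an η3-butadienyl form, so that ethyl transfer from 13 and reductive elimination place ethyl trans to C10 and the dienyl chain cis, which is the 8Z geometry. The closest known reaction type is the tandem trans-selective alkenylation–alkylation of 1,1-dibromoalkenes, in which alkylation of the intermediate 2-bromo-1,3-diene proceeds with inversion of alkene geometry under bisphosphine ligation. No ring is closed and no stereocenter is created; C4, C5 and C10 are not touched, and the C6=C7 E geometry comes from the syn-hydrozirconation. The step needs trans-selectivity in the first coupling, which the C10 branch next to the cis bromine and the wide-bite-angle DPEphos ligand should secure, and clean inversion in the second, which the chelating bisphosphine favors, whereas a bulky monophosphine catalyst such as Pd(t-Bu3P)2 would give retention and the 8E isomer.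

Step 9
Reactants: 17 (2S,3S,6S)-2-[(1E,3Z,5R)-3-ethyl-5-methyl-8-(trimethylsilyl)octa-1,3-dien-7-yn-1-yl]-6-methoxy-3-methyl-3,6-dihydro-2H-pyran
Product: 18 (2S,3S,6S)-2-[(1E,3Z,5R)-3-ethyl-5-methylocta-1,3-dien-7-yn-1-yl]-6-methoxy-3-methyl-3,6-dihydro-2H-pyran
Conditions: K2CO3, MeOH/THF, rt
Reagents that add atoms: none
Why: Protodesilylation of the alkynylsilane under mild base, to which the acetal and the diene are inert.

Step 10
Reactants: 18 (2S,3S,6S)-2-[(1E,3Z,5R)-3-ethyl-5-methylocta-1,3-dien-7-yn-1-yl]-6-methoxy-3-methyl-3,6-dihydro-2H-pyran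
Product: 19 2-[(1E,4R,5Z,7E)-6-ethyl-8-[(2S,3S,6S)-6-methoxy-3-methyl-3,6-dihydro-2H-pyran-2-yl]-4-methylocta-1,5,7-trien-1-yl]-4,4,5,5-tetramethyl-1,3,2-dioxaborolane
Conditions: pinacolborane, Cp2Zr(H)Cl (10 mol %), Et3N (10 mol %), CH2Cl2, rt
Reagents that add atoms: pinacolborane, CC1(C)OBOC1(C)C
Why: Zirconium-catalyzed syn-hydroboration of the terminal alkyne puts boron on C13 with E geometry, the internal diene and ring alkene being far less reactive than the terminal alkyne.

**C14–C24 alkenyl iodide**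

Step 11
Reactants: 20 (R)-3-bromo-2-methylpropan-1-ol
Product: 21 (R)-(3-bromo-2-methylpropoxy)(tert-butyl)dimethylsilane
Conditions: TBSCl, imidazole, CH2Cl2, 0 °C → rt
Reagents that add atoms: tert-butyldimethylsilyl chloride, CC(C)(C)[Si](C)(C)Cl
Why: Standard silylation masks the hydroxyl (future C19) so that the bromide (future C21) can be metalated.

Step 12
Reactants: 21 (R)-(3-bromo-2-methylpropoxy)(tert-butyl)dimethylsilane; 22 ethyl but-2-ynoate
Product: 25 ethyl (S,E)-6-(tert-butyldimethylsilyloxy)-3,5-dimethylhex-2-enoate, via alkylmagnesium bromide 23 (not isolated), via alkylcopper 24 (not isolated)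
Conditions: Mg, THF, 40 °C; CuBr·SMe2, THF, −78 °C; 22, −78 °C; MeOH then aq. NH4Cl at −78 °C
Reagents that add atoms: none
Why: Syn-carbocupration of the ynoate by the alkylcopper followed by cold protonation of the alkenylcopper forms C21–C22 and puts the new chain trans to the ester, giving the 22E trisubstituted enoate.

Step 13
Reactants: 25 ethyl (S,E)-6-(tert-butyldimethylsilyloxy)-3,5-dimethylhex-2-enoate
Product: 26 ethyl (S,E)-6-hydroxy-3,5-dimethylhex-2-enoate
Conditions: camphorsulfonic acid (cat.), EtOH/CH2Cl2, 0 °C → rt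
Reagents that add atoms: none
Why: Acid-catalyzed solvolysis of the primary silyl ether, chosen over fluoride so that no alkoxide is formed that could add to the enoate.

Step 14
Reactants: 26 ethyl (S,E)-6-hydroxy-3,5-dimethylhex-2-enoate
Product: 27 ethyl (S,E)-3,5-dimethyl-6-oxohex-2-enoate
Conditions: Dess–Martin periodinane, NaHCO3, CH2Cl2, 0 °C → rt; used crude
Reagents that add atoms: none
Why: Buffered Dess–Martin oxidation gives the C19 aldehyde without epimerizing C20.

Step 15
Reactants: 6 (S)-4-benzyl-3-propionyloxazolidin-2-one; 27 ethyl (S,E)-3,5-dimethyl-6-oxohex-2-enoate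
Product: 29 ethyl (2E,5S,6R,7S)-8-[(S)-4-benzyl-2-oxooxazolidin-3-yl]-6-hydroxy-3,5,7-trimethyl-8-oxooct-2-enoate, via dibutylboron Z-enolate 28 (not isolated)
Conditions: 6, Bu2BOTf, i-Pr2NEt, CH2Cl2, 0 °C; 27, −78 → 0 °C; pH 7 buffer, MeOH, H2O2
Reagents that add atoms: none
Why: Evans syn-aldol reaction through a closed Zimmerman–Traxler transition state of the Z-boron enolate, in which the auxiliary sets C18 (S) and C19 (R) and should override the bias of the C20 center to give the all-syn triad.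

Step 16
Reactants: 29 ethyl (2E,5S,6R,7S)-8-[(S)-4-benzyl-2-oxooxazolidin-3-yl]-6-hydroxy-3,5,7-trimethyl-8-oxooct-2-enoate
Product: 30 ethyl (2E,5S,6R,7S)-8-[(S)-4-benzyl-2-oxooxazolidin-3-yl]-6-(tert-butyldimethylsilyloxy)-3,5,7-trimethyl-8-oxooct-2-enoate
Conditions: TBSOTf, 2,6-lutidine, CH2Cl2, −78 → 0 °C
Reagents that add atoms: tert-butyldimethylsilyl trifluoromethanesulfonate, CC(C)(C)[Si](C)(C)OS(=O)(=O)C(F)(F)F
Why: Silylation of the hindered C19 hydroxyl with the silyl triflate, giving an ether that lasts until the final step.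

Step 17
Reactants: 30 ethyl (2E,5S,6R,7S)-8-[(S)-4-benzyl-2-oxooxazolidin-3-yl]-6-(tert-butyldimethylsilyloxy)-3,5,7-trimethyl-8-oxooct-2-enoate
Product: 31 ethyl (2E,5S,6R,7R)-6-(tert-butyldimethylsilyloxy)-8-hydroxy-3,5,7-trimethyloct-2-enoate
Conditions: LiBH4, H2O (1 equiv), Et2O, 0 °C
Reagents that add atoms: none
Why: Reductive cleavage of the activated imide carbonyl by LiBH4 at 0 °C, which should be much faster than reduction of the conjugated ethyl ester.

Step 18
Reactants: 31 ethyl (2E,5S,6R,7R)-6-(tert-butyldimethylsilyloxy)-8-hydroxy-3,5,7-trimethyloct-2-enoate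
Product: 32 ethyl (2E,5S,6R,7S)-6-(tert-butyldimethylsilyloxy)-3,5,7-trimethyl-8-oxooct-2-enoate
Conditions: Dess–Martin periodinane, NaHCO3, CH2Cl2, 0 °C → rt; used crude
Reagents that add atoms: none
Why: Buffered Dess–Martin oxidation gives the C17 aldehyde without epimerizing C18 or eliminating the β-silyloxy group.

Step 19
Reactants: 33 (tert-butyldimethylsilyloxy)acetaldehyde
Product: 34 rac-1-(tert-butyldimethylsilyloxy)pent-3-yn-2-ol
Conditions: prop-1-ynylmagnesium bromide, THF, −78 → 0 °C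
Reagents that add atoms: prop-1-ynylmagnesium bromide, CC#C[Mg]Br
Why: Grignard addition of the alkynyl nucleophile to the aldehyde assembles the C14–C16 unit with its hydroxymethyl carbon.

Step 20
Reactants: 34 rac-1-(tert-butyldimethylsilyloxy)pent-3-yn-2-ol
Product: 35 1-(tert-butyldimethylsilyloxy)pent-3-yn-2-one
Conditions: Dess–Martin periodinane, NaHCO3, CH2Cl2, 0 °C → rt
Reagents that add atoms: none
Why: Dess–Martin oxidation of the propargylic alcohol gives the ynone needed for enantioselective reduction.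

Step 21
Reactants: 35 1-(tert-butyldimethylsilyloxy)pent-3-yn-2-one
Product: 36 (R)-1-(tert-butyldimethylsilyloxy)pent-3-yn-2-ol
Conditions: Ru[(S,S)-TsNCH(Ph)CH(Ph)NH](p-cymene) (1 mol %), i-PrOH, rt
Reagents that add atoms: none
Why: Noyori asymmetric transfer hydrogenation of an alkynyl ketone, in which the catalyst distinguishes the alkynyl group from the CH2OSi group and sets the carbinol center that is later transferred to C16.

Step 22
Reactants: 36 (R)-1-(tert-butyldimethylsilyloxy)pent-3-yn-2-ol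
Product: 37 (R)-1-(tert-butyldimethylsilyloxy)pent-3-yn-2-yl methanesulfonate
Conditions: MsCl, Et3N, CH2Cl2, −78 → 0 °C; used at once
Reagents that add atoms: methanesulfonyl chloride, CS(=O)(=O)Cl
Why: O-Sulfonylation with retention gives the propargylic leaving group for the palladium–zinc propargylation.

Step 23
Reactants: 32 ethyl (2E,5S,6R,7S)-6-(tert-butyldimethylsilyloxy)-3,5,7-trimethyl-8-oxooct-2-enoate; 37 (R)-1-(tert-butyldimethylsilyloxy)pent-3-yn-2-yl methanesulfonate
Product: 39 ethyl (2E,5S,6R,7R,8R,9S)-6-(tert-butyldimethylsilyloxy)-9-[(tert-butyldimethylsilyloxy)methyl]-8-hydroxy-3,5,7-trimethyldodec-2-en-10-ynoate, via allenylzinc 38 (not isolated)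
Conditions: 37 (1.5 equiv), Pd(OAc)2 (5 mol %), PPh3 (5 mol %), Et2Zn (13, 3 equiv), THF, −78 → −20 °C
Reagents that add atoms: none
Why: Marshall propargylation, in which anti-SN2' attack of zerovalent palladium on the mesylate, transmetalation to the (M)-allenylzinc and syn-SE2' addition to the aldehyde through a cyclic transition state transfer the mesylate center to C16 with net inversion (S) and should give the anti C16/C17 relationship, C17 being oxidized later.

Step 24
Reactants: 39 ethyl (2E,5S,6R,7R,8R,9S)-6-(tert-butyldimethylsilyloxy)-9-[(tert-butyldimethylsilyloxy)methyl]-8-hydroxy-3,5,7-trimethyldodec-2-en-10-ynoate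
Product: 41 ethyl (2E,5S,6R,7R,8R,9S,10E)-6-(tert-butyldimethylsilyloxy)-9-[(tert-butyldimethylsilyloxy)methyl]-8-hydroxy-11-iodo-3,5,7-trimethyldodeca-2,10-dienoate, via C14 alkenylzirconocene chloride 40 (not isolated)
Conditions: Cp2Zr(H)Cl (3.5 equiv), THF, rt → 40 °C; then I2, THF, 0 °C
Reagents that add atoms: iodine, II
Why: Hydrozirconation–iodination, in which syn addition under equilibrating conditions places zirconium on the methyl-bearing C14, away from the C16 branch, and iodinolysis with retention gives the 14E alkenyl iodide, one equivalent of the hydride being consumed by the C17 hydroxyl.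

Step 25
Reactants: 41 ethyl (2E,5S,6R,7R,8R,9S,10E)-6-(tert-butyldimethylsilyloxy)-9-[(tert-butyldimethylsilyloxy)methyl]-8-hydroxy-11-iodo-3,5,7-trimethyldodeca-2,10-dienoate
Product: 42 (2E,5S,6R,7R,8R,9S,10E)-6-(tert-butyldimethylsilyloxy)-9-[(tert-butyldimethylsilyloxy)methyl]-8-hydroxy-11-iodo-3,5,7-trimethyldodeca-2,10-dienoic acid
Conditions: LiOH, THF/MeOH/H2O, rt → 40 °C; then 1 M HCl to pH 4
Reagents that add atoms: lithium hydroxide, [Li+].[OH-]
Why: Saponification of the ethyl ester at the last stage where no base-sensitive ketone or lactone is present, so that the acid needs no further protection.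

**Fragment union and endgame**

Step 26
Reactants: 19 2-[(1E,4R,5Z,7E)-6-ethyl-8-[(2S,3S,6S)-6-methoxy-3-methyl-3,6-dihydro-2H-pyran-2-yl]-4-methylocta-1,5,7-trien-1-yl]-4,4,5,5-tetramethyl-1,3,2-dioxaborolane; 42 (2E,5S,6R,7R,8R,9S,10E)-6-(tert-butyldimethylsilyloxy)-9-[(tert-butyldimethylsilyloxy)methyl]-8-hydroxy-11-iodo-3,5,7-trimethyldodeca-2,10-dienoic acid
Product: 43 (2E,5S,6R,7R,8R,9S,10E,12E,15R,16Z,18E)-6-(tert-butyldimethylsilyloxy)-9-[(tert-butyldimethylsilyloxy)methyl]-17-ethyl-8-hydroxy-19-[(2S,3S,6S)-6-methoxy-3-methyl-3,6-dihydro-2H-pyran-2-yl]-3,5,7,11,15-pentamethylnonadeca-2,10,12,16,18-pentaenoic acid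
Conditions: Pd(PPh3)4 (10 mol %), TlOEt (4 equiv), THF/H2O (3:1), rt, dark
Reagents that add atoms: none
Why: Suzuki–Miyaura coupling of the E-alkenylboronate with the E-alkenyl iodide forms C13–C14 with retention at both partners, the thallium base allowing room-temperature coupling in the presence of the carboxylate, the free hydroxyl and the acetal.

Step 27
Reactants: 43 (2E,5S,6R,7R,8R,9S,10E,12E,15R,16Z,18E)-6-(tert-butyldimethylsilyloxy)-9-[(tert-butyldimethylsilyloxy)methyl]-17-ethyl-8-hydroxy-19-[(2S,3S,6S)-6-methoxy-3-methyl-3,6-dihydro-2H-pyran-2-yl]-3,5,7,11,15-pentamethylnonadeca-2,10,12,16,18-pentaenoic acid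
Product: 44 (2E,5S,6R,7R,8R,9S,10E,12E,15R,16Z,18E)-6-(tert-butyldimethylsilyloxy)-9-[(tert-butyldimethylsilyloxy)methyl]-17-ethyl-8-hydroxy-19-[(2S,3S)-6-hydroxy-3-methyl-3,6-dihydro-2H-pyran-2-yl]-3,5,7,11,15-pentamethylnonadeca-2,10,12,16,18-pentaenoic acid (lactol anomers)
Conditions: PPTS, acetone/H2O (4:1), rt
Reagents that add atoms: water, O
Why: Mild acid hydrolysis of the allylic mixed acetal through its conjugated oxocarbenium ion gives the lactol under conditions that the two silyl ethers should survive.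

Step 28
Reactants: 44 (2E,5S,6R,7R,8R,9S,10E,12E,15R,16Z,18E)-6-(tert-butyldimethylsilyloxy)-9-[(tert-butyldimethylsilyloxy)methyl]-17-ethyl-8-hydroxy-19-[(2S,3S)-6-hydroxy-3-methyl-3,6-dihydro-2H-pyran-2-yl]-3,5,7,11,15-pentamethylnonadeca-2,10,12,16,18-pentaenoic acid
Product: 45 (2E,5S,6R,7S,9S,10E,12E,15R,16Z,18E)-6-(tert-butyldimethylsilyloxy)-9-[(tert-butyldimethylsilyloxy)methyl]-17-ethyl-3,5,7,11,15-pentamethyl-19-[(2S,3S)-3-methyl-6-oxo-3,6-dihydro-2H-pyran-2-yl]-8-oxononadeca-2,10,12,16,18-pentaenoic acid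
Conditions: Dess–Martin periodinane (excess), pyridine, CH2Cl2, 0 °C → rt
Reagents that add atoms: none
Why: Dess–Martin oxidation converts the lactol into the lactone and the C17 carbinol into the ketone in one operation under buffered, non-basic conditions, so that the epimerizable C16 and C18 centers flanking the new ketone should be preserved.

Step 29
Reactants: 45 (2E,5S,6R,7S,9S,10E,12E,15R,16Z,18E)-6-(tert-butyldimethylsilyloxy)-9-[(tert-butyldimethylsilyloxy)methyl]-17-ethyl-3,5,7,11,15-pentamethyl-19-[(2S,3S)-3-methyl-6-oxo-3,6-dihydro-2H-pyran-2-yl]-8-oxononadeca-2,10,12,16,18-pentaenoic acid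
Product: 46 kazusamycin A
Conditions: HF·pyridine, pyridine, THF, 0 °C → rt
Reagents that add atoms: none
Why: Buffered acidic fluoride desilylation removes both silyl ethers without the basic conditions that would trigger retro-aldol cleavage, β-elimination of the C16 hydroxymethyl group or opening of the lactone.

## Compound list

1 | (E)-but-2-enal | C/C=C/C=O | starting material
2 | (1E,3E)-1-methoxypenta-1,3-diene (carried with its 1Z isomer) | CO/C=C/C=C/C | intermediate
3 | 3-(trimethylsilyl)prop-2-ynal | C[Si](C)(C)C#CC=O | starting material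
4 | (2R,3S,6S)-6-methoxy-3-methyl-2-[(trimethylsilyl)ethynyl]-3,6-dihydro-2H-pyran (all-cis) | C[Si](C)(C)C#C[C@@H]1O[C@H](OC)C=C[C@@H]1C | intermediate
5 | (2R,3S,6S)-2-ethynyl-6-methoxy-3-methyl-3,6-dihydro-2H-pyran | C#C[C@@H]1O[C@H](OC)C=C[C@@H]1C | intermediate
6 | (S)-4-benzyl-3-propionyloxazolidin-2-one | CCC(=O)N1[C@@H](Cc2ccccc2)COC1=O | starting material
7 | 3-bromo-1-(trimethylsilyl)prop-1-yne | C[Si](C)(C)C#CCBr | starting material
8 | sodium (Z)-enolate of 6 (not isolated) | C/C=C(\[O-])N1[C@@H](Cc2ccccc2)COC1=O.[Na+] | intermediate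
9 | (S)-4-benzyl-3-[(R)-2-methyl-5-(trimethylsilyl)pent-4-ynoyl]oxazolidin-2-one | C[C@H](CC#C[Si](C)(C)C)C(=O)N1[C@@H](Cc2ccccc2)COC1=O | intermediate
10 | (R)-2-methyl-5-(trimethylsilyl)pent-4-yn-1-ol | C[C@H](CC#C[Si](C)(C)C)CO | intermediate
11 | (R)-2-methyl-5-(trimethylsilyl)pent-4-ynal | C[C@H](CC#C[Si](C)(C)C)C=O | intermediate
12 | (R)-(6,6-dibromo-4-methylhex-5-en-1-yn-1-yl)trimethylsilane, i.e. (R)-1,1-dibromo-3-methyl-6-(trimethylsilyl)hex-1-en-5-yne | BrC(Br)=C[C@H](C)CC#C[Si](C)(C)C | intermediate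
13 | diethylzinc | CC[Zn]CC | starting material
14 | chloro{(E)-2-[(2R,3S,6S)-6-methoxy-3-methyl-3,6-dihydro-2H-pyran-2-yl]vinyl}zirconocene (not isolated) | Cl[Zr](/C=C/[C@@H]1O[C@H](OC)C=C[C@@H]1C)(C1C=CC=C1)C1C=CC=C1 | intermediate
15 | (E)-2-[(2R,3S,6S)-6-methoxy-3-methyl-3,6-dihydro-2H-pyran-2-yl]vinylzinc chloride (not isolated) | Cl[Zn]/C=C/[C@@H]1O[C@H](OC)C=C[C@@H]1C | intermediate
16 | (2S,3S,6S)-2-[(1E,3Z,5R)-3-bromo-5-methyl-8-(trimethylsilyl)octa-1,3-dien-7-yn-1-yl]-6-methoxy-3-methyl-3,6-dihydro-2H-pyran (not isolated) | Br/C(=C\[C@H](C)CC#C[Si](C)(C)C)/C=C/[C@@H]1O[C@H](OC)C=C[C@@H]1C | intermediate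
17 | (2S,3S,6S)-2-[(1E,3Z,5R)-3-ethyl-5-methyl-8-(trimethylsilyl)octa-1,3-dien-7-yn-1-yl]-6-methoxy-3-methyl-3,6-dihydro-2H-pyran | CCC(=C/[C@H](C)CC#C[Si](C)(C)C)/C=C/[C@@H]1O[C@H](OC)C=C[C@@H]1C | intermediate
18 | (2S,3S,6S)-2-[(1E,3Z,5R)-3-ethyl-5-methylocta-1,3-dien-7-yn-1-yl]-6-methoxy-3-methyl-3,6-dihydro-2H-pyran | CCC(=C/[C@H](C)CC#C)/C=C/[C@@H]1O[C@H](OC)C=C[C@@H]1C | intermediate
19 | 2-[(1E,4R,5Z,7E)-6-ethyl-8-[(2S,3S,6S)-6-methoxy-3-methyl-3,6-dihydro-2H-pyran-2-yl]-4-methylocta-1,5,7-trien-1-yl]-4,4,5,5-tetramethyl-1,3,2-dioxaborolane | CCC(=C/[C@H](C)C/C=C/B1OC(C)(C)C(C)(C)O1)/C=C/[C@@H]1O[C@H](OC)C=C[C@@H]1C | intermediate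
20 | (R)-3-bromo-2-methylpropan-1-ol | OC[C@@H](C)CBr | starting material
21 | (R)-(3-bromo-2-methylpropoxy)(tert-butyl)dimethylsilane | CC(C)(C)[Si](C)(C)OC[C@@H](C)CBr | intermediate
22 | ethyl but-2-ynoate | CC#CC(=O)OCC | starting material
23 | [(R)-3-(tert-butyldimethylsilyloxy)-2-methylpropyl]magnesium bromide (not isolated) | CC(C)(C)[Si](C)(C)OC[C@@H](C)C[Mg]Br | intermediate
24 | [(R)-3-(tert-butyldimethylsilyloxy)-2-methylpropyl]copper (not isolated) | CC(C)(C)[Si](C)(C)OC[C@@H](C)C[Cu] | intermediate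
25 | ethyl (S,E)-6-(tert-butyldimethylsilyloxy)-3,5-dimethylhex-2-enoate | CCOC(=O)/C=C(\C)C[C@H](C)CO[Si](C)(C)C(C)(C)C | intermediate
26 | ethyl (S,E)-6-hydroxy-3,5-dimethylhex-2-enoate | CCOC(=O)/C=C(\C)C[C@H](C)CO | intermediate
27 | ethyl (S,E)-3,5-dimethyl-6-oxohex-2-enoate | CCOC(=O)/C=C(\C)C[C@H](C)C=O | intermediate
28 | dibutylboron (Z)-enolate of 6 (not isolated) | C/C=C(\OB(CCCC)CCCC)N1[C@@H](Cc2ccccc2)COC1=O | intermediate
29 | ethyl (2E,5S,6R,7S)-8-[(S)-4-benzyl-2-oxooxazolidin-3-yl]-6-hydroxy-3,5,7-trimethyl-8-oxooct-2-enoate | O=C1OC[C@H](Cc2ccccc2)N1C(=O)[C@@H](C)[C@H](O)[C@@H](C)C/C(C)=C/C(=O)OCC | intermediate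
30 | ethyl (2E,5S,6R,7S)-8-[(S)-4-benzyl-2-oxooxazolidin-3-yl]-6-(tert-butyldimethylsilyloxy)-3,5,7-trimethyl-8-oxooct-2-enoate | O=C1OC[C@H](Cc2ccccc2)N1C(=O)[C@@H](C)[C@H](O[Si](C)(C)C(C)(C)C)[C@@H](C)C/C(C)=C/C(=O)OCC | intermediate
31 | ethyl (2E,5S,6R,7R)-6-(tert-butyldimethylsilyloxy)-8-hydroxy-3,5,7-trimethyloct-2-enoate | OC[C@@H](C)[C@H](O[Si](C)(C)C(C)(C)C)[C@@H](C)C/C(C)=C/C(=O)OCC | intermediate
32 | ethyl (2E,5S,6R,7S)-6-(tert-butyldimethylsilyloxy)-3,5,7-trimethyl-8-oxooct-2-enoate | O=C[C@@H](C)[C@H](O[Si](C)(C)C(C)(C)C)[C@@H](C)C/C(C)=C/C(=O)OCC | intermediate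
33 | (tert-butyldimethylsilyloxy)acetaldehyde | CC(C)(C)[Si](C)(C)OCC=O | starting material
34 | rac-1-(tert-butyldimethylsilyloxy)pent-3-yn-2-ol | CC#CC(O)CO[Si](C)(C)C(C)(C)C | intermediate
35 | 1-(tert-butyldimethylsilyloxy)pent-3-yn-2-one | CC#CC(=O)CO[Si](C)(C)C(C)(C)C | intermediate
36 | (R)-1-(tert-butyldimethylsilyloxy)pent-3-yn-2-ol | CC#C[C@@H](O)CO[Si](C)(C)C(C)(C)C | intermediate
37 | (R)-1-(tert-butyldimethylsilyloxy)pent-3-yn-2-yl methanesulfonate | CC#C[C@@H](OS(C)(=O)=O)CO[Si](C)(C)C(C)(C)C | intermediate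
38 | (M)-[5-(tert-butyldimethylsilyloxy)penta-2,3-dien-2-yl](ethyl)zinc (not isolated; M axial chirality, not encoded in the SMILES) | CC[Zn]C(C)=C=CCO[Si](C)(C)C(C)(C)C | intermediate
39 | ethyl (2E,5S,6R,7R,8R,9S)-6-(tert-butyldimethylsilyloxy)-9-[(tert-butyldimethylsilyloxy)methyl]-8-hydroxy-3,5,7-trimethyldodec-2-en-10-ynoate | CC#C[C@@H](CO[Si](C)(C)C(C)(C)C)[C@@H](O)[C@@H](C)[C@H](O[Si](C)(C)C(C)(C)C)[C@@H](C)C/C(C)=C/C(=O)OCC | intermediate
40 | C14 alkenylzirconocene chloride of 39, with C17 oxygen bound to zirconium (not isolated) | Cl[Zr](C1C=CC=C1)(C1C=CC=C1)/C(C)=C/[C@@H](CO[Si](C)(C)C(C)(C)C)[C@@H](O[Zr](Cl)(C1C=CC=C1)C1C=CC=C1)[C@@H](C)[C@H](O[Si](C)(C)C(C)(C)C)[C@@H](C)C/C(C)=C/C(=O)OCC | intermediate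
41 | ethyl (2E,5S,6R,7R,8R,9S,10E)-6-(tert-butyldimethylsilyloxy)-9-[(tert-butyldimethylsilyloxy)methyl]-8-hydroxy-11-iodo-3,5,7-trimethyldodeca-2,10-dienoate | I/C(C)=C/[C@@H](CO[Si](C)(C)C(C)(C)C)[C@@H](O)[C@@H](C)[C@H](O[Si](C)(C)C(C)(C)C)[C@@H](C)C/C(C)=C/C(=O)OCC | intermediate
42 | (2E,5S,6R,7R,8R,9S,10E)-6-(tert-butyldimethylsilyloxy)-9-[(tert-butyldimethylsilyloxy)methyl]-8-hydroxy-11-iodo-3,5,7-trimethyldodeca-2,10-dienoic acid | I/C(C)=C/[C@@H](CO[Si](C)(C)C(C)(C)C)[C@@H](O)[C@@H](C)[C@H](O[Si](C)(C)C(C)(C)C)[C@@H](C)C/C(C)=C/C(=O)O | intermediate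
43 | (2E,5S,6R,7R,8R,9S,10E,12E,15R,16Z,18E)-6-(tert-butyldimethylsilyloxy)-9-[(tert-butyldimethylsilyloxy)methyl]-17-ethyl-8-hydroxy-19-[(2S,3S,6S)-6-methoxy-3-methyl-3,6-dihydro-2H-pyran-2-yl]-3,5,7,11,15-pentamethylnonadeca-2,10,12,16,18-pentaenoic acid | CCC(=C/[C@H](C)C/C=C/C(C)=C/[C@@H](CO[Si](C)(C)C(C)(C)C)[C@@H](O)[C@@H](C)[C@H](O[Si](C)(C)C(C)(C)C)[C@@H](C)C/C(C)=C/C(=O)O)/C=C/[C@@H]1O[C@H](OC)C=C[C@@H]1C | intermediate
44 | lactol of 43: 6-hydroxy-3-methyl-3,6-dihydro-2H-pyran-2-yl terminus (2S,3S; C1 anomers) | CCC(=C/[C@H](C)C/C=C/C(C)=C/[C@@H](CO[Si](C)(C)C(C)(C)C)[C@@H](O)[C@@H](C)[C@H](O[Si](C)(C)C(C)(C)C)[C@@H](C)C/C(C)=C/C(=O)O)/C=C/[C@@H]1OC(O)C=C[C@@H]1C | intermediate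
45 | (2E,5S,6R,7S,9S,10E,12E,15R,16Z,18E)-6-(tert-butyldimethylsilyloxy)-9-[(tert-butyldimethylsilyloxy)methyl]-17-ethyl-3,5,7,11,15-pentamethyl-19-[(2S,3S)-3-methyl-6-oxo-3,6-dihydro-2H-pyran-2-yl]-8-oxononadeca-2,10,12,16,18-pentaenoic acid | CCC(=C/[C@H](C)C/C=C/C(C)=C/[C@@H](CO[Si](C)(C)C(C)(C)C)C(=O)[C@@H](C)[C@H](O[Si](C)(C)C(C)(C)C)[C@@H](C)C/C(C)=C/C(=O)O)/C=C/[C@@H]1OC(=O)C=C[C@@H]1C | intermediate
46 | kazusamycin A | CCC(=C/[C@H](C)C/C=C/C(C)=C/[C@@H](CO)C(=O)[C@@H](C)[C@H](O)[C@@H](C)C/C(C)=C/C(=O)O)/C=C/[C@@H]1OC(=O)C=C[C@@H]1C | target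

## Step count and risks

Total step count: 29.
Longest linear sequence: 15 steps (from 20 through steps 11–18 and 23–29 to 46).

Steps most likely to fail:

**Step 8 (key step).** The second coupling may proceed partly with retention, so that the 8E isomer forms alongside the 8Z product. The first coupling may lose its trans-selectivity, or both bromines may be substituted by the alkenyl group. β-Hydride elimination from the ethylpalladium intermediate may reduce the C8–Br bond, and zinc halides may ionize the allylic acetal.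
The fallback keeps both C8 bonds on one gem-dihalide carbon but makes the 8Z geometry independent of inversion. It sets out from aldehyde 11, which is converted with PPh3 and CCl4 into (R)-(6,6-dichloro-4-methylhex-5-en-1-yn-1-yl)trimethylsilane F1. Trans-selective monoethylation of this dichloroalkene with 13 under Pd(DPEphos)Cl2 catalysis should give (R,Z)-(6-chloro-4-methyloct-5-en-1-yn-1-yl)trimethylsilane F2, in which ethyl is trans and chlorine cis to C10. Negishi coupling of this alkenyl chloride with alkenylzinc 15 under Pd(t-Bu3P)2, which proceeds with retention, then places the dienyl chain cis to C10 and comes back to the route at 17.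

**Step 23.** The allenylzinc may lose silyloxide by β-elimination through its propargylzinc tautomer, or racemize before it adds. The reagent-controlled anti addition is anti-Felkin with respect to C18 and may be slow or poorly selective at C17.
The fallback sets C16 by an auxiliary-controlled aldol reaction and brings the iodoalkene ready-made, so that step 24 is bypassed as well. Pent-3-yn-1-ol is hydrozirconated with excess Cp2Zr(H)Cl and iodinated to (E)-4-iodopent-3-en-1-ol F3, the regioisomer being removed. Oxidation with CrO3/H2SO4 in acetone gives (E)-4-iodopent-3-enoic acid F4. Activation as the pivalic mixed anhydride and reaction with lithiated (R)-4-benzyloxazolidin-2-one gives (R)-4-benzyl-3-[(E)-4-iodopent-3-enoyl]oxazolidin-2-one F5. The fallback sets out from aldehyde 32: the dibutylboron dienolate of F5 (Bu2BOTf, i-Pr2NEt) should add at its α-carbon to 32 to give the syn-aldol adduct, ethyl (2E,5S,6R,7R,8S,9R,10E)-9-[(R)-4-benzyl-2-oxooxazolidine-3-carbonyl]-6-(tert-butyldimethylsilyloxy)-8-hydroxy-11-iodo-3,5,7-trimethyldodeca-2,10-dienoate F6. LiBH4 cleavage gives ethyl (2E,5S,6R,7R,8R,9S,10E)-6-(tert-butyldimethylsilyloxy)-8-hydroxy-9-(hydroxymethyl)-11-iodo-3,5,7-trimethyldodeca-2,10-dienoate F7. Selective silylation of the primary hydroxyl (TBSCl, imidazole) comes back to the route at 41.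

**Step 24.** The excess zirconium hydride may reduce the conjugated ester. Delivery of hydride directed by the C17 alkoxide may place the metal on C15, and the alkenylzirconium may be protonated before iodination.
The fallback abandons zirconium. It sets out from alkyne 39: palladium-catalyzed syn-hydrostannation (n-Bu3SnH, PdCl2(PPh3)2, THF), which tolerates the ester and the free hydroxyl and puts tin on the less hindered C14, should give ethyl (2E,5S,6R,7R,8R,9S,10E)-6-(tert-butyldimethylsilyloxy)-9-[(tert-butyldimethylsilyloxy)methyl]-8-hydroxy-3,5,7-trimethyl-11-(tributylstannyl)dodeca-2,10-dienoate F8. Iododestannylation with I2 in CH2Cl2 at 0 °C, with retention, comes back to the route at 41.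

## Further compounds

F1 | step 8 | (R)-(6,6-dichloro-4-methylhex-5-en-1-yn-1-yl)trimethylsilane | ClC(Cl)=C[C@H](C)CC#C[Si](C)(C)C
F2 | step 8 | (R,Z)-(6-chloro-4-methyloct-5-en-1-yn-1-yl)trimethylsilane | CC/C(Cl)=C/[C@H](C)CC#C[Si](C)(C)C
F3 | step 23 | (E)-4-iodopent-3-en-1-ol | I/C(C)=C/CCO
F4 | step 23 | (E)-4-iodopent-3-enoic acid | I/C(C)=C/CC(=O)O
F5 | step 23 | (R)-4-benzyl-3-[(E)-4-iodopent-3-enoyl]oxazolidin-2-one | I/C(C)=C/CC(=O)N1[C@H](Cc2ccccc2)COC1=O
F6 | step 23 | ethyl (2E,5S,6R,7R,8S,9R,10E)-9-[(R)-4-benzyl-2-oxooxazolidine-3-carbonyl]-6-(tert-butyldimethylsilyloxy)-8-hydroxy-11-iodo-3,5,7-trimethyldodeca-2,10-dienoate | I/C(C)=C/[C@@H](C(=O)N1[C@H](Cc2ccccc2)COC1=O)[C@@H](O)[C@@H](C)[C@H](O[Si](C)(C)C(C)(C)C)[C@@H](C)C/C(C)=C/C(=O)OCC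
F7 | step 23 | ethyl (2E,5S,6R,7R,8R,9S,10E)-6-(tert-butyldimethylsilyloxy)-8-hydroxy-9-(hydroxymethyl)-11-iodo-3,5,7-trimethyldodeca-2,10-dienoate | I/C(C)=C/[C@@H](CO)[C@@H](O)[C@@H](C)[C@H](O[Si](C)(C)C(C)(C)C)[C@@H](C)C/C(C)=C/C(=O)OCC
F8 | step 24 | ethyl (2E,5S,6R,7R,8R,9S,10E)-6-(tert-butyldimethylsilyloxy)-9-[(tert-butyldimethylsilyloxy)methyl]-8-hydroxy-3,5,7-trimethyl-11-(tributylstannyl)dodeca-2,10-dienoate | CCCC[Sn](CCCC)(CCCC)/C(C)=C/[C@@H](CO[Si](C)(C)C(C)(C)C)[C@@H](O)[C@@H](C)[C@H](O[Si](C)(C)C(C)(C)C)[C@@H](C)C/C(C)=C/C(=O)OCC
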